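(The readings were computed with made-up constants, and the scatter is random.)

Start from what the overall equation keeps constant: each Q made takes one E and one G, so as a working assumption [E] − [G] stays at its charged value through a run, and a reading of Q then gives both [E] and [G].

| flask | E | G | X | time |
|---|---|---|---|---|
| ash | 0.300 M | 0.330 M | 0.00300 M |  |
| larch | 0.300 M | 0.330 M | 0.00450 M |  |
| maple | 0.300 M | 0.170 M | 0.00300 M |  |
| birch | 0.300 M | 0.0510 M | 0.00300 M | 86 h |

- ash run (time / h: [Q] / M): 3.4: 0.0378; 5.4: 0.0542; 8.6: 0.0764; 14: 0.1033; 22: 0.1277; 34: 0.1526; 54: 0.1655; 86: 0.1773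
- larch run (time / h: [Q] / M): 3.4: 0.0534; 5.4: 0.0765; 8.6: 0.1017; 14: 0.1328; 22: 0.1619; 34: 0.1805; 54: 0.1965; 86: 0.2055
- maple run (time / h: [Q] / M): 3.4: 0.0206; 5.4: 0.0288; 8.6: 0.0435; 14: 0.0578; 22: 0.0746; 34: 0.0844; 54: 0.0987; 86: 0.1053

(readings scatter by 0.002 M)

- apparent order in [G] of the starting rate, round the charge of the ash run (the rate where two percent of its E have turned into Q)
- apparent order in [X] of the starting rate, round the charge of the ash run (the rate where two percent of its E have turned into Q)
- Q in the birch run at 86 h, as a share of the E charged

- Overall: E + G -> Q, with X as catalyst.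
- Constant volume, constant temperature.
- A reading of a species includes what of it is bound.
- An order is taken over about fifteen percent of the charge, up and down.

Try the plain estimate first and compare the first readings at 3.4 h: maple against ash gives an order in G of 0.915, and larch against ash an order in X of 0.852. Distrust both, because by then ash has turned more E into Q than maple and larch more than ash.

To remove that bias, divide the rate r of making Q by [E] and by [G] and subtract: ln([E]/[G]) changes at r([E] − [G])/([E][G]). If r = k[X][E][G], with k a constant, then the change in ln([E]/[G]) since the start, divided by [E] − [G], grows at k[X] whatever the charges. Ash at 86 h stands at 4.11 M⁻¹, and this number, Θ, is the clock, with a scatter there of about 0.107 M⁻¹.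

Maple at that time reads 4.11 M⁻¹, level with ash on the same X, so take the order in G as 1. Larch reads 6.01 M⁻¹, an order in X of 0.936 as a reading, which within the scatter allows 1.

But the clock does not run steadily. In ash it runs at 0.128 M⁻¹ h⁻¹ up to 3.4 h and at 0.0181 M⁻¹ h⁻¹ from 54 h to 86 h, slower. Yet larch at 86 h stands higher than ash from the same E and G, so I do not read the slowing as an equilibrium.

Birch has the X and E of ash, so give it the mean clock of ash and maple at 86 h. G is its limiting reagent, which caps Q at 17.0% of the E, and my reckoning gives 11.6%. The doubt remains that 0.0510 M of G lies below both tested charges.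

The forecast, a little above my figure, says 0.97 for G, 1 for X and 11.8% for birch, within 11% to 13%, and holds that “The plateaus are therefore catalyst death, not equilibrium”.

The birch flask gives 11.3%, inside that range; round the charge of ash the orders come to 1.0 in G and 1.0 in X, and the mechanism is:

    X + E ⇌ XE, settled at all times (1.600 M⁻¹)
    XE + G → Q + X + L (40.68 M⁻¹ h⁻¹)
    X + E → Qe + E (0.1224 M⁻¹ h⁻¹)
    E → Lx (0.01750 h⁻¹)

The rate in maple is 0.50 of that in ash once the same Q has been made, beside a charge ratio of G of 0.515. Reckoned on the same working assumption, although the scheme also turns E into Lx, birch's clock at 86 h works out at 3.92 M⁻¹, behind the reading for ash. Larch reaches a quarter of its E in Q at 5.30 h, where its clock reads 0.995 M⁻¹, against 0.992 M⁻¹ for ash's clock at 5.4 h scaled by the X ratio.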